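**Retrosynthetic overview**
1. Building blocks: (R)-linalool 1, oxidised to enal 2 (all ten terpenoid carbons and the only purchased stereocentre); 2,4,6-trihydroxyacetophenone 3 and dichlorobutene 4, joined to the dearomatised trione 5 (chlorobutenyl = acid-proof masked prenyl).
2. Key disconnection: bonds C1'–C1 and C2–C6 by an intramolecular Diels–Alder reaction of the Knoevenagel diene 6, giving spiro cycloadduct 7 (cyclopentane, cyclohexene and spiro centre in one step).
3. C7–OH: from the ring alkene of 7, captured by the 1,3-diaxial enol oxygen as bridged enol ether 8 (sets C7) and released by hydroxide at the end.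
4. Prenyl groups: from the two alkenyl chlorides by methyl cross-coupling (9), before the bridge is opened to target 10.
5. Ring order: trione ring (aromatic ring of 3, dearomatised in step 2), then cyclopentane and cyclohexene together (step 3), then a temporary oxolane bridge (step 4, opened in step 6).

Locants used below: terpenoid carbons keep linalool numbering C1–C8 (C3 and C7 are the carbinol carbons, C2/C6 the ring-fusion carbons). Trione ring: C1' (spiro), C2' (C=O beside the bis-alkylated carbon), C3' (bis-alkylated), C4', C5' (acetyl-bearing), C6' (C=O beside C5').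

Assumption: 1,3-dichlorobut-2-ene is used as the commercial E/Z mixture; only the E isomer is named and drawn, and the geometry of these two arms is erased in step 5, so no separation is needed.

**Step 1**
Reactants: 1 (R)-(−)-linalool
Product: 2 (2E,6R)-6-hydroxy-2,6-dimethylocta-2,7-dienal
Conditions: SeO2 (1.1 equiv), 1,4-dioxane/EtOH 9:1, 80 °C, 5 h
Reagents that add atoms: selenium dioxide O=[Se]=O
Why: Riley allylic oxidation (ene reaction, then [2,3]-sigmatropic shift) attacks only the E-methyl of the trisubstituted alkene and runs through to the E-enal; no stereocentre is formed and the carbinol carbon is untouched.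

**Step 2**
Reactants: 3 2,4,6-trihydroxyacetophenone; 4 (E)-1,3-dichlorobut-2-ene (2.2 equiv)
Product: 5 2-acetyl-4,4-bis[(E)-3-chlorobut-2-enyl]cyclohexane-1,3,5-trione (3-enol)
Conditions: NaOMe (3 equiv), NaI (0.1 equiv), MeOH, 0 °C to rt, 16 h; 1 M HCl work-up
Reagents that add atoms: none
Why: Double C-alkylation of the phloroglucinol anion by the allylic chloride end of the reagent (SN2; the vinylic C–Cl is inert) dearomatises the ring when the second group enters the same carbon, the standard route to gem-dialkyl acylphloroglucinols; a modest yield is expected and no stereocentre is formed.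

**Step 3**
Reactants: 5; 2 (1.2 equiv)
Product: 7 spiro cycloadduct (trans-fused hexahydroindene spiro-linked at C1' to the trione ring; 1'S 2S 3R 6R), via alkylidene trione 6 (not isolated)
Conditions: ethylenediammonium diacetate (0.2 equiv), 4 Å molecular sieves, toluene, 60 °C 2 h, then 120 °C (sealed tube) 24 h
Reagents that add atoms: none
Why: Knoevenagel condensation gives the 1,1-diacyl diene 6, whose oxa-6π closure is reversible at this temperature while the intramolecular Diels–Alder reaction onto the vinyl group (three-atom tether, fused mode) is not; suprafacial addition through the tether-exo transition state gives the trans C2/C6 fusion, a hydrogen bond from C3–OH to the Z carbonyl oxygen puts OH (not CH3) on the C1 side so that C2 and C6 follow from the linalool centre, and the spiro configuration follows from the alkylidene geometry with C2'=O cis to the diene; the spiro epimer is an expected by-product, removed by chromatography.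

**Step 4**
Reactants: 7
Product: 8 bridged enol ether (oxygen links C7 to C6'; C6'=C5' enol ether, C4' ketone; 1'R 2S 3R 6R 7S)
Conditions: TsOH·H2O (0.2 equiv), CH2Cl2, 0 °C to rt, 6 h
Reagents that add atoms: none
Why: Acid-catalysed intramolecular hydroalkoxylation: Markovnikov protonation of the trisubstituted ring alkene gives the tertiary C7 cation, which is captured from the lower face by the enol oxygen of the axial C6' carbonyl lying 1,3-diaxial to it, fixing C7 (O axial, CH3 equatorial); the chloroalkenes are too electron-poor to be protonated, C3–OH cannot reach C7 across the trans fusion, and the spiro epimer cannot cyclise.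

**Step 5**
Reactants: 8
Product: 9 bridged enol ether with two prenyl groups at C3'
Conditions: MeZnCl (6 equiv, THF), Pd(P(t-Bu)3)2 (5 mol %), THF/NMP 2:1, 70 °C, 12 h
Reagents that add atoms: methylzinc chloride C[Zn]Cl
Why: Negishi cross-coupling: the bulky electron-rich phosphine lets zerovalent palladium insert into unactivated alkenyl C–Cl bonds, MeZnCl tolerates the ketones, the vinylogous ester and the zinc alkoxide of C3–OH, and both E and Z chlorides give the same gem-dimethyl alkene; no stereocentre is touched.

**Step 6**
Reactants: 9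
Product: 10 target CNP0266834.3 (1'S 2S 3R 6R 7S)
Conditions: LiOH·H2O (5 equiv), THF/H2O 3:1, 40 °C, 8 h; then 0.5 M HCl to pH 4 at 0 °C
Reagents that add atoms: lithium hydroxide [Li+].[OH-] (its oxygen ends on C6')
Why: Vinylogous ester saponification (addition–elimination of hydroxide at the doubly activated C6') expels the tertiary alkoxide with the C7–O bond intact, so C7 keeps its configuration; the resulting triketone enolate resists further attack and mild acidification gives 10.

**Compound list**
1 | (R)-(−)-linalool, (3R)-3,7-dimethylocta-1,6-dien-3-ol | C=C[C@](C)(O)CCC=C(C)C | starting material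
2 | (2E,6R)-6-hydroxy-2,6-dimethylocta-2,7-dienal | C=C[C@](C)(O)CC/C=C(\C)C=O | intermediate
3 | 2,4,6-trihydroxyacetophenone | CC(=O)c1c(O)cc(O)cc1O | starting material
4 | (E)-1,3-dichlorobut-2-ene | ClC/C=C(\C)Cl | starting material
5 | 2-acetyl-4,4-bis[(E)-3-chlorobut-2-enyl]cyclohexane-1,3,5-trione, 3-enol | CC(=O)C1=C(O)C(C/C=C(\C)Cl)(C/C=C(\C)Cl)C(=O)CC1=O | intermediate
6 | alkylidene trione: 5 carrying at C1' the (2E,6R)-6-hydroxy-2,6-dimethylocta-2,7-dienylidene group, C2'=O cis to the chain | CC(=O)C1=C(O)C(C/C=C(\C)Cl)(C/C=C(\C)Cl)C(=O)/C(=C\C(C)=C\CC[C@@](C)(O)C=C)C1=O | intermediate (not isolated)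
7 | spiro cycloadduct: trans-fused hexahydroindene (C3 carbinol, C7=C8 alkene) spiro at C1'; 1'S,2S,3R,6R | CC(=O)C1=C(O)C(C/C=C(\C)Cl)(C/C=C(\C)Cl)C(=O)[C@@]2(C[C@H]3[C@@H](CC[C@@]3(C)O)C(C)=C2)C1=O | intermediate
8 | bridged enol ether (C7–O–C6'), chlorobutenyl arms; 1'R,2S,3R,6R,7S | CC(=O)C1=C2O[C@@]3(C)C[C@@]2(C[C@H]4[C@H]3CC[C@@]4(C)O)C(=O)C(C/C=C(\C)Cl)(C/C=C(\C)Cl)C1=O | intermediate
9 | bridged enol ether (C7–O–C6'), prenyl arms; 1'R,2S,3R,6R,7S | CC(=O)C1=C2O[C@@]3(C)C[C@@]2(C[C@H]4[C@H]3CC[C@@]4(C)O)C(=O)C(CC=C(C)C)(CC=C(C)C)C1=O | intermediate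
10 | CNP0266834.3; 1'S,2S,3R,6R,7S | CC(=O)C1=C(O)C(CC=C(C)C)(CC=C(C)C)C(=O)[C@@]2(C[C@H]3[C@@H](CC[C@@]3(C)O)[C@@](C)(O)C2)C1=O | target

**Totals**
Total steps: 6. Longest linear sequence: 5 steps (1 → 2 → 7 → 8 → 9 → 10, or 3 → 5 → 7 → 8 → 9 → 10).

**Three steps most likely to fail**

Step 3 is the highest risk. The condensation of the α-branched enal may stall at the 2H-pyran valence isomer or give bis-adducts, and selectivity at the spiro centre is not assured. The fallback makes the diene by C–C coupling and dehydrogenation instead of condensation; it sets out from 2 and 5 and comes back at 6. NaBH4/CeCl3·7H2O reduction of 2 gives (2E,6R)-2,6-dimethylocta-2,7-diene-1,6-diol F1. ClCO2Me/pyridine converts only the primary hydroxyl into the methyl carbonate F2. Pd(PPh3)4 (zerovalent palladium) couples F2 through its primary allyl terminus with the free ring carbon C1' of 5 to give the C-allylated trione F3. DDQ in benzene dehydrogenates F3 to 6 at room temperature, free of amine and water; 6 is then heated, or treated with Me2AlCl at low temperature, to give 7. This does not help if the cycloaddition itself is unselective.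

Step 4 may fail because the tertiary C3–OH can ionise or dehydrate under the acid. The fallback replaces protonation by halocyclisation and radical reduction; it sets out from 7 and comes back at 8. I2/NaHCO3 in MeCN at 0 °C attacks only the electron-rich ring alkene, and the axial C6' enolate oxygen opens the iodonium trans-diaxially to give the C8-iodo bridged ether F4. Bu3SnH/AIBN in toluene at 80 °C then removes the iodine (the alkenyl chlorides survive) to give 8.

Step 5 may fail through sluggish oxidative addition or chelation of palladium by the substrate. The fallback changes the masked prenyl group to allyl and builds the prenyl groups by olefination; it sets out from 3 and comes back at 9. Allyl bromide/NaOMe converts 3 into the diallyl trione F5. Condensation with 2 under the step 3 conditions gives the alkylidene trione F6 (not isolated) and its cycloadduct F7. TsOH closes the bridged enol ether F8. OsO4 (cat.)/NaIO4/2,6-lutidine cleaves both allyl groups to the dialdehyde F9. Wittig olefination with Ph3P=CMe2 (from isopropyltriphenylphosphonium iodide and KN(SiMe3)2, −78 °C) gives 9. Cross-metathesis of F8 with 2-methylbut-2-ene is avoided because gem-diallyl groups ring-close.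

**Further compounds**
F1 | step 3 | (2E,6R)-2,6-dimethylocta-2,7-diene-1,6-diol | C=C[C@](C)(O)CC/C=C(\C)CO
F2 | step 3 | (2E,6R)-6-hydroxy-2,6-dimethylocta-2,7-dienyl methyl carbonate | C=C[C@](C)(O)CC/C=C(\C)COC(=O)OC
F3 | step 3 | 5 C-allylated at C1' with the (2E,6R)-6-hydroxy-2,6-dimethylocta-2,7-dienyl group (enol form) | CC(=O)C1=C(O)C(C/C=C(\C)Cl)(C/C=C(\C)Cl)C(O)=C(C/C(C)=C/CC[C@@](C)(O)C=C)C1=O
F4 | step 4 | C8-iodo bridged enol ether (iodine axial, anti to the ether oxygen) | CC(=O)C1=C2O[C@@]3(C)[C@H](I)[C@@]2(C[C@H]4[C@H]3CC[C@@]4(C)O)C(=O)C(C/C=C(\C)Cl)(C/C=C(\C)Cl)C1=O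
F5 | step 5 | 2-acetyl-4,4-diallylcyclohexane-1,3,5-trione, 3-enol | CC(=O)C1=C(O)C(CC=C)(CC=C)C(=O)CC1=O
F6 | step 5 | diallyl alkylidene trione (not isolated) | CC(=O)C1=C(O)C(CC=C)(CC=C)C(=O)/C(=C\C(C)=C\CC[C@@](C)(O)C=C)C1=O
F7 | step 5 | diallyl spiro cycloadduct | CC(=O)C1=C(O)C(CC=C)(CC=C)C(=O)[C@@]2(C[C@H]3[C@@H](CC[C@@]3(C)O)C(C)=C2)C1=O
F8 | step 5 | diallyl bridged enol ether | CC(=O)C1=C2O[C@@]3(C)C[C@@]2(C[C@H]4[C@H]3CC[C@@]4(C)O)C(=O)C(CC=C)(CC=C)C1=O
F9 | step 5 | bridged enol ether with two 2-oxoethyl groups at C3' | CC(=O)C1=C2O[C@@]3(C)C[C@@]2(C[C@H]4[C@H]3CC[C@@]4(C)O)C(=O)C(CC=O)(CC=O)C1=O
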